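**Retrosynthetic overview**

1. The pyran ring is opened at C2–C3. The (2S)-flavan is traced to benzylidene malonate 12, a benzyl aryl ether in which ring A carries C4=C3(CO2allyl)2 ortho to the O1–CH2–(ring B) unit. A hydride-shift/ring-closure cascade makes C2–C3 and the C2 stereocentre, and the two esters are then removed (deallylation/decarboxylation, then Barton decarboxylation).
2. Enabling feature: the C2–H bonds sit between O1 and ring B, whose 4'-oxygen is para to the carbon bearing C2, so they are hydridic. O1 (on C8a) is ortho to C4a, which places these hydrogens 1,5 to C4. The C7 oxygen para to C4a is worn as an acetate so that C4 stays electrophilic.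
3. The ether comes from Mitsunobu union of ring-B benzyl alcohol 5 with aldehyde 7. The two ring-B prenyl groups are installed by bromine–lithium exchange and directed ortho-metalation, each followed by copper-mediated prenylation. The C6 1,1-dimethylallyl group comes from aromatic Claisen rearrangement of the C7 prenyl ether.
4. Ring order: rings A and B are bought as benzenes; the pyran ring is the only ring made, in step 9.

Key step: step 9

Abbreviations: Ar = 3,4-bis(methoxymethoxy)-2,5-bis(3-methylbut-2-en-1-yl)phenyl; prenyl = 3-methylbut-2-en-1-yl; MOM = methoxymethyl.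

Remark: the sense of induction of the scandium/N,N'-dioxide catalyst in step 9 cannot be predicted safely, so the ligand enantiomer is assumed to be fixed by a preliminary screen. The (2R) descriptor of diester 14 and the (2S) descriptor of the target describe the same spatial arrangement, because two ester groups raise the CIP rank of C3 above that of the aryl carbon.

**Step 1**
Reactants: 1 3-bromo-4,5-dihydroxybenzaldehyde
Product: 2 3-bromo-4,5-bis(methoxymethoxy)benzaldehyde
Conditions: MOMCl, iPr2NEt, CH2Cl2, 0 °C → rt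
Reagents that add atoms: chloromethyl methyl ether (MOMCl), COCCl
Why: O-alkylation of both phenols (acetal protection) gives ethers that later direct metalation, keep ring B electron-rich and survive base, heat and radicals.

**Step 2**
Reactants: 2 3-bromo-4,5-bis(methoxymethoxy)benzaldehyde
Product: 3 [3-bromo-4,5-bis(methoxymethoxy)phenyl]methanol
Conditions: NaBH4, MeOH, 0 °C
Reagents that add atoms: none
Why: Chemoselective borohydride reduction of the aldehyde should leave the aryl bromide and the acetals untouched.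

**Step 3**
Reactants: 3 [3-bromo-4,5-bis(methoxymethoxy)phenyl]methanol
Product: 4 [3,4-bis(methoxymethoxy)-5-prenylphenyl]methanol
Conditions: n-BuLi (2.2 equiv), THF, −78 °C; CuBr·SMe2; prenyl bromide, −78 → 0 °C; H2O
Reagents that add atoms: prenyl bromide (1-bromo-3-methylbut-2-ene), CC(C)=CCBr
Why: Deprotonation of the alcohol and bromine–lithium exchange give an acetal-chelated aryllithium, and transmetalation to copper followed by SN2 allylic substitution (organocopper allylation) should deliver the linear prenyl group.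

**Step 4**
Reactants: 4 [3,4-bis(methoxymethoxy)-5-prenylphenyl]methanol
Product: 5 [3,4-bis(methoxymethoxy)-2,5-diprenylphenyl]methanol (ArCH2OH)
Conditions: n-BuLi (2.3 equiv), TMEDA, Et2O, 0 °C; CuBr·SMe2, −40 °C; prenyl bromide, −40 °C → rt; H2O
Reagents that add atoms: prenyl bromide (1-bromo-3-methylbut-2-ene), CC(C)=CCBr
Why: Directed ortho-metalation should remove the ring hydrogen between the lithium alkoxide and the C3 acetal (the cooperatively activated site) faster than the benzylic/allylic hydrogens of the first prenyl group, and the arylcopper is prenylated as in step 3.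

**Step 5**
Reactants: 6 2,4-dihydroxybenzaldehyde
Product: 7 2-hydroxy-4-(prenyloxy)benzaldehyde
Conditions: prenyl bromide, K2CO3 (1 equiv), acetone, reflux
Reagents that add atoms: prenyl bromide (1-bromo-3-methylbut-2-ene), CC(C)=CCBr
Why: Williamson etherification should be selective for the 4-hydroxyl because the 2-hydroxyl is held in a hydrogen bond to the formyl group.

**Step 6**
Reactants: 7 2-hydroxy-4-(prenyloxy)benzaldehyde; 5 ArCH2OH
Product: 8 2-(ArCH2O)-4-(prenyloxy)benzaldehyde
Conditions: PPh3, DIAD, THF, 0 °C → rt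
Reagents that add atoms: none
Why: Mitsunobu etherification of an acidic salicylaldehyde hydroxyl with a primary benzylic alcohol avoids making the labile electron-rich benzylic halide.

**Step 7**
Reactants: 8 2-(ArCH2O)-4-(prenyloxy)benzaldehyde
Product: 9 2-(ArCH2O)-4-hydroxy-5-(2-methylbut-3-en-2-yl)benzaldehyde
Conditions: PhNEt2, 190 °C, sealed tube, Ar
Reagents that add atoms: none
Why: Aromatic Claisen rearrangement ([3,3]-sigmatropic, with allyl inversion) should place the 1,1-dimethylallyl group on the ortho carbon para to the ArCH2O oxygen, since the other ortho carbon lies between two oxygen substituents and is more hindered, and the amine solvent suppresses acid-promoted cyclization of the freed phenol.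

**Step 8**
Reactants: 9 2-(ArCH2O)-4-hydroxy-5-(2-methylbut-3-en-2-yl)benzaldehyde; 10 diallyl malonate
Product: 12 diallyl 2-{[4-acetoxy-2-(ArCH2O)-5-(2-methylbut-3-en-2-yl)phenyl]methylidene}malonate, via phenolic benzylidene malonate 11 (not isolated)
Conditions: piperidine (cat.), AcOH (cat.), PhMe, reflux, Dean–Stark; then rt, Ac2O, pyridine, DMAP (cat.)
Reagents that add atoms: acetic anhydride, CC(=O)OC(C)=O
Why: Knoevenagel condensation followed by O-acetylation; while the para-hydroxyl is free the benzylidene malonate is too electron-rich for a thermal hydride shift during heating, and acetylation then arms the acceptor at room temperature.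

**Step 9**
Reactants: 12 diallyl 2-{[4-acetoxy-2-(ArCH2O)-5-(2-methylbut-3-en-2-yl)phenyl]methylidene}malonate
Product: 14 diallyl (2R)-7-acetoxy-2-Ar-6-(2-methylbut-3-en-2-yl)chromane-3,3-dicarboxylate, via oxocarbenium malonate zwitterion 13 (not isolated)
Conditions: Sc(OTf)3 (10 mol %), C2-symmetric N,N'-dioxide ligand (from L- or D-pipecolic acid, 2,6-diisopropylanilide arms, propane-1,3-diyl bridge; 11 mol %), 4 Å MS, ClCH2CH2Cl, 30 °C
Reagents that add atoms: none
Why: This is a hydride-transfer-initiated cyclization (internal-redox C–H functionalization of the tert-amino-effect type), whose ether version converts ortho-(benzyloxy)benzylidene malonates into 2-arylchroman-3,3-dicarboxylates under Sc(OTf)3 and whose chiral Lewis acid variants rely on two-point binding of the malonate. Bound to the chiral scandium complex, C4 becomes electrophilic enough to take a hydride from the benzylic O–CH2 group through a six-membered 1,5-shift, giving zwitterion 13, whose scandium-bound malonate carbon (C3) then adds to the aryl oxocarbenium carbon (C2). The pyran ring (O1–C2–C3–C4–C4a–C8a) closes in a 6-(enolexo)-endo-trig Mannich/aldol-type mode. C2 is the only stereocentre formed (C3 bears two identical esters) and is controlled by the ligand on scandium: the complex selects one of the two enantiotopic benzylic hydrogens, which fixes the geometry and helical sense of the contact ion pair, and this pair should collapse faster than it relaxes. The step needs chemoselectivity for hydride transfer over Lewis-acid ionization of the benzylic ether and over capture of the oxocarbenium by the 2'-prenyl alkene, plus a negligible unligated background. The first is secured by the 4'-acetal oxygen para to C2 (making C2–H the most hydridic bond) together with the 7-acetate that keeps C4 electrophilic, the second by the fast intramolecular six-ring collapse of the ion pair, and the third by the slight excess of ligand at 30 °C.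

**Step 10**
Reactants: 14 diallyl (2R)-7-acetoxy-2-Ar-6-(2-methylbut-3-en-2-yl)chromane-3,3-dicarboxylate
Product: 16 (2S)-7-acetoxy-2-Ar-6-(2-methylbut-3-en-2-yl)chromane-3-carboxylic acid (both C3 epimers), via malonic acid 15 (not isolated)
Conditions: Pd(PPh3)4 (5 mol %), HCO2H, Et3N, THF, rt; aq citric acid work-up; then dioxane, 100 °C
Reagents that add atoms: none
Why: Tsuji–Trost deallylation with formate as hydride source (zerovalent palladium) unmasks both acids under neutral conditions that spare the aryl acetate and acetals, and the free geminal diacid then decarboxylates thermally without forming a C3 enolate, so O1 is not expelled and C2 is not scrambled by retro-oxa-Michael opening; the new C3 centre is of no consequence.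

**Step 11**
Reactants: 16 (2S)-7-acetoxy-2-Ar-6-(2-methylbut-3-en-2-yl)chromane-3-carboxylic acid
Product: 18 (2S)-2-Ar-6-(2-methylbut-3-en-2-yl)chroman-7-yl acetate, via Barton ester 17 (not isolated)
Conditions: N-hydroxypyridine-2-thione, DCC, CH2Cl2, 0 °C → rt, dark; then t-BuSH (10 equiv), hν (tungsten lamp), 20 °C
Reagents that add atoms: none
Why: Barton reductive decarboxylation: the thiohydroxamate ester fragments under visible light to the secondary C3 radical, which the thiol should quench faster than it can add to the 2'-prenyl alkene (a 6-exo process), leaving C2 untouched.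

**Step 12**
Reactants: 18 (2S)-2-Ar-6-(2-methylbut-3-en-2-yl)chroman-7-yl acetate
Product: 19 4-[(2S)-7-hydroxy-6-(2-methylbut-3-en-2-yl)-3,4-dihydro-2H-chromen-2-yl]-3,6-bis(3-methylbut-2-en-1-yl)benzene-1,2-diol (target)
Conditions: HCl (1.25 M in MeOH), 0 °C → rt, Ar
Reagents that add atoms: none
Why: Acid-catalysed methanolysis (transacetalization of both MOM ethers and transesterification of the aryl acetate) should free the three phenols in one operation under conditions mild enough to spare the prenyl groups and the benzylic C2–O1 bond.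

**Compound list**

1 | 3-bromo-4,5-dihydroxybenzaldehyde | O=Cc1cc(O)c(O)c(Br)c1 | starting material
2 | 3-bromo-4,5-bis(methoxymethoxy)benzaldehyde | O=Cc1cc(OCOC)c(OCOC)c(Br)c1 | intermediate
3 | [3-bromo-4,5-bis(methoxymethoxy)phenyl]methanol | OCc1cc(OCOC)c(OCOC)c(Br)c1 | intermediate
4 | [3,4-bis(methoxymethoxy)-5-(3-methylbut-2-en-1-yl)phenyl]methanol | OCc1cc(OCOC)c(OCOC)c(CC=C(C)C)c1 | intermediate
5 | [3,4-bis(methoxymethoxy)-2,5-bis(3-methylbut-2-en-1-yl)phenyl]methanol | OCc1cc(CC=C(C)C)c(OCOC)c(OCOC)c1CC=C(C)C | intermediate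
6 | 2,4-dihydroxybenzaldehyde | O=Cc1ccc(O)cc1O | starting material
7 | 2-hydroxy-4-[(3-methylbut-2-en-1-yl)oxy]benzaldehyde | O=Cc1ccc(OCC=C(C)C)cc1O | intermediate
8 | 2-{[3,4-bis(methoxymethoxy)-2,5-bis(3-methylbut-2-en-1-yl)phenyl]methoxy}-4-[(3-methylbut-2-en-1-yl)oxy]benzaldehyde | O=Cc1ccc(OCC=C(C)C)cc1OCc1cc(CC=C(C)C)c(OCOC)c(OCOC)c1CC=C(C)C | intermediate
9 | 2-{[3,4-bis(methoxymethoxy)-2,5-bis(3-methylbut-2-en-1-yl)phenyl]methoxy}-4-hydroxy-5-(2-methylbut-3-en-2-yl)benzaldehyde | O=Cc1cc(C(C)(C)C=C)c(O)cc1OCc1cc(CC=C(C)C)c(OCOC)c(OCOC)c1CC=C(C)C | intermediate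
10 | diallyl malonate (bis(prop-2-en-1-yl) propanedioate) | C=CCOC(=O)CC(=O)OCC=C | starting material
11 | diallyl 2-[(2-{[3,4-bis(methoxymethoxy)-2,5-bis(3-methylbut-2-en-1-yl)phenyl]methoxy}-4-hydroxy-5-(2-methylbut-3-en-2-yl)phenyl)methylidene]propanedioate | C=CCOC(=O)C(C(=O)OCC=C)=Cc1cc(C(C)(C)C=C)c(O)cc1OCc1cc(CC=C(C)C)c(OCOC)c(OCOC)c1CC=C(C)C | intermediate
12 | diallyl 2-[(4-acetoxy-2-{[3,4-bis(methoxymethoxy)-2,5-bis(3-methylbut-2-en-1-yl)phenyl]methoxy}-5-(2-methylbut-3-en-2-yl)phenyl)methylidene]propanedioate | C=CCOC(=O)C(C(=O)OCC=C)=Cc1cc(C(C)(C)C=C)c(OC(C)=O)cc1OCc1cc(CC=C(C)C)c(OCOC)c(OCOC)c1CC=C(C)C | intermediate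
13 | zwitterion formed from 12 by 1,5-hydride shift: aryl oxocarbenium ion with malonate carbanion (drawn metal-free) | C=CCOC(=O)[C-](Cc1cc(C(C)(C)C=C)c(OC(C)=O)cc1[O+]=Cc1cc(CC=C(C)C)c(OCOC)c(OCOC)c1CC=C(C)C)C(=O)OCC=C | intermediate
14 | diallyl (2R)-7-acetoxy-2-[3,4-bis(methoxymethoxy)-2,5-bis(3-methylbut-2-en-1-yl)phenyl]-6-(2-methylbut-3-en-2-yl)-2H-chromene-3,3(4H)-dicarboxylate | C=CC(C)(C)c1cc2c(cc1OC(C)=O)O[C@H](c1cc(CC=C(C)C)c(OCOC)c(OCOC)c1CC=C(C)C)C(C(=O)OCC=C)(C(=O)OCC=C)C2 | intermediate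
15 | (2R)-7-acetoxy-2-[3,4-bis(methoxymethoxy)-2,5-bis(3-methylbut-2-en-1-yl)phenyl]-6-(2-methylbut-3-en-2-yl)-2H-chromene-3,3(4H)-dicarboxylic acid | C=CC(C)(C)c1cc2c(cc1OC(C)=O)O[C@H](c1cc(CC=C(C)C)c(OCOC)c(OCOC)c1CC=C(C)C)C(C(=O)O)(C(=O)O)C2 | intermediate
16 | (2S)-7-acetoxy-2-[3,4-bis(methoxymethoxy)-2,5-bis(3-methylbut-2-en-1-yl)phenyl]-6-(2-methylbut-3-en-2-yl)-3,4-dihydro-2H-chromene-3-carboxylic acid (both C3 epimers) | C=CC(C)(C)c1cc2c(cc1OC(C)=O)O[C@H](c1cc(CC=C(C)C)c(OCOC)c(OCOC)c1CC=C(C)C)C(C(=O)O)C2 | intermediate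
17 | 2-thioxopyridin-1(2H)-yl (2S)-7-acetoxy-2-[3,4-bis(methoxymethoxy)-2,5-bis(3-methylbut-2-en-1-yl)phenyl]-6-(2-methylbut-3-en-2-yl)-3,4-dihydro-2H-chromene-3-carboxylate (both C3 epimers) | C=CC(C)(C)c1cc2c(cc1OC(C)=O)O[C@H](c1cc(CC=C(C)C)c(OCOC)c(OCOC)c1CC=C(C)C)C(C(=O)On1ccccc1=S)C2 | intermediate
18 | (2S)-2-[3,4-bis(methoxymethoxy)-2,5-bis(3-methylbut-2-en-1-yl)phenyl]-6-(2-methylbut-3-en-2-yl)-3,4-dihydro-2H-chromen-7-yl acetate | C=CC(C)(C)c1cc2c(cc1OC(C)=O)O[C@H](c1cc(CC=C(C)C)c(OCOC)c(OCOC)c1CC=C(C)C)CC2 | intermediate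
19 | 4-[(2S)-7-hydroxy-6-(2-methylbut-3-en-2-yl)-3,4-dihydro-2H-chromen-2-yl]-3,6-bis(3-methylbut-2-en-1-yl)benzene-1,2-diol | C=CC(C)(C)c1cc2c(cc1O)O[C@H](c1cc(CC=C(C)C)c(O)c(O)c1CC=C(C)C)CC2 | target

**Step count**

Total: 12 steps. Longest linear sequence: 11 steps (steps 1–4, then 6–12); step 5 is the short second branch.

**Steps most likely to fail**

Step 9. The chiral complex may discriminate poorly between the two enantiotopic benzylic hydrogens. Free Sc(OTf)3 may drive a racemic background or ionize the electron-rich benzylic ether. The oxocarbenium may be captured by the 2'-prenyl alkene before the ion pair collapses. The fallback leaves hydride-shift chemistry and closes the pyran ring at O1–C2 by known steps, setting out from 5 and 7: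
- MnO2 oxidation of 5 gives 3,4-bis(methoxymethoxy)-2,5-bis(3-methylbut-2-en-1-yl)benzaldehyde F1.
- MeMgBr gives 1-[3,4-bis(methoxymethoxy)-2,5-bis(3-methylbut-2-en-1-yl)phenyl]ethan-1-ol F2, and Dess–Martin periodinane gives the methyl ketone 1-[3,4-bis(methoxymethoxy)-2,5-bis(3-methylbut-2-en-1-yl)phenyl]ethan-1-one F3.
- Claisen–Schmidt condensation of F3 with 7 (KOH, EtOH) gives (E)-1-Ar-3-[2-hydroxy-4-(prenyloxy)phenyl]prop-2-en-1-one F4.
- Conjugate reduction (Zn dust, NH4Cl, aqueous EtOH) gives 1-Ar-3-[2-hydroxy-4-(prenyloxy)phenyl]propan-1-one F5.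
- Asymmetric transfer hydrogenation with RuCl(p-cymene)[(R,R)-TsDPEN] and HCO2H/Et3N gives (1R)-1-Ar-3-[2-hydroxy-4-(prenyloxy)phenyl]propan-1-ol F6.
- Intramolecular Mitsunobu etherification (PPh3, DIAD) closes the ring with inversion to (2S)-2-Ar-7-(prenyloxy)chromane F7.
- Aromatic Claisen rearrangement as in step 7 gives (2S)-2-Ar-6-(2-methylbut-3-en-2-yl)chroman-7-ol F8, and Ac2O/pyridine brings the material back to the route at 18.

Step 7. The allyl unit may migrate to the ortho carbon between the two ring oxygens instead of the one para to the ether oxygen, and the freed phenol may react further with its neighbouring 1,1-dimethylallyl group at 190 °C (ene-type cyclization, abnormal Claisen). The fallback builds the quaternary benzylic carbon by cross-coupling instead of a sigmatropic shift, setting out from 6: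
- Bromination (Br2, AcOH) gives 5-bromo-2,4-dihydroxybenzaldehyde F9.
- TBSCl/imidazole silylates the non-chelated hydroxyl to give 5-bromo-4-[(tert-butyldimethylsilyl)oxy]-2-hydroxybenzaldehyde F10.
- Mitsunobu etherification with 5 gives 2-(ArCH2O)-5-bromo-4-[(tert-butyldimethylsilyl)oxy]benzaldehyde F11.
- Branch-selective Suzuki–Miyaura coupling with prenylboronic acid pinacol ester (Pd(OAc)2, a bulky biarylphosphine chosen for coupling at the tertiary allyl terminus, K3PO4) gives 2-(ArCH2O)-4-[(tert-butyldimethylsilyl)oxy]-5-(2-methylbut-3-en-2-yl)benzaldehyde F12.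
- TBAF removes the silyl group and returns to the route at 9.

Step 12. Protic acid may add a freed phenol across its neighbouring prenyl alkene (chroman formation), or ionize the benzylic C2–O1 bond, faster than the acetals and the hindered acetate are solvolysed. The fallback separates the two unmaskings and avoids protic acid, setting out from 18:
- ZnBr2 and n-PrSH in CH2Cl2 at 0 °C remove both acetals by thiol capture to give (2S)-2-[3,4-dihydroxy-2,5-bis(3-methylbut-2-en-1-yl)phenyl]-6-(2-methylbut-3-en-2-yl)chroman-7-yl acetate F13.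
- K2CO3 in degassed MeOH at 0 °C, quenched with NH4Cl, removes the acetate and arrives at 19.

**Further compounds**

F1 | step 9 | 3,4-bis(methoxymethoxy)-2,5-bis(3-methylbut-2-en-1-yl)benzaldehyde | O=Cc1cc(CC=C(C)C)c(OCOC)c(OCOC)c1CC=C(C)C
F2 | step 9 | 1-[3,4-bis(methoxymethoxy)-2,5-bis(3-methylbut-2-en-1-yl)phenyl]ethan-1-ol (racemic) | CC(O)c1cc(CC=C(C)C)c(OCOC)c(OCOC)c1CC=C(C)C
F3 | step 9 | 1-[3,4-bis(methoxymethoxy)-2,5-bis(3-methylbut-2-en-1-yl)phenyl]ethan-1-one | CC(=O)c1cc(CC=C(C)C)c(OCOC)c(OCOC)c1CC=C(C)C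
F4 | step 9 | (E)-1-[3,4-bis(methoxymethoxy)-2,5-bis(3-methylbut-2-en-1-yl)phenyl]-3-{2-hydroxy-4-[(3-methylbut-2-en-1-yl)oxy]phenyl}prop-2-en-1-one | O=C(/C=C/c1ccc(OCC=C(C)C)cc1O)c1cc(CC=C(C)C)c(OCOC)c(OCOC)c1CC=C(C)C
F5 | step 9 | 1-[3,4-bis(methoxymethoxy)-2,5-bis(3-methylbut-2-en-1-yl)phenyl]-3-{2-hydroxy-4-[(3-methylbut-2-en-1-yl)oxy]phenyl}propan-1-one | O=C(CCc1ccc(OCC=C(C)C)cc1O)c1cc(CC=C(C)C)c(OCOC)c(OCOC)c1CC=C(C)C
F6 | step 9 | (1R)-1-[3,4-bis(methoxymethoxy)-2,5-bis(3-methylbut-2-en-1-yl)phenyl]-3-{2-hydroxy-4-[(3-methylbut-2-en-1-yl)oxy]phenyl}propan-1-ol | O[C@H](CCc1ccc(OCC=C(C)C)cc1O)c1cc(CC=C(C)C)c(OCOC)c(OCOC)c1CC=C(C)C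
F7 | step 9 | (2S)-2-[3,4-bis(methoxymethoxy)-2,5-bis(3-methylbut-2-en-1-yl)phenyl]-7-[(3-methylbut-2-en-1-yl)oxy]-3,4-dihydro-2H-chromene | CC(C)=CCOc1ccc2c(c1)O[C@H](c1cc(CC=C(C)C)c(OCOC)c(OCOC)c1CC=C(C)C)CC2
F8 | step 9 | (2S)-2-[3,4-bis(methoxymethoxy)-2,5-bis(3-methylbut-2-en-1-yl)phenyl]-6-(2-methylbut-3-en-2-yl)-3,4-dihydro-2H-chromen-7-ol | C=CC(C)(C)c1cc2c(cc1O)O[C@H](c1cc(CC=C(C)C)c(OCOC)c(OCOC)c1CC=C(C)C)CC2
F9 | step 7 | 5-bromo-2,4-dihydroxybenzaldehyde | O=Cc1cc(Br)c(O)cc1O
F10 | step 7 | 5-bromo-4-[(tert-butyldimethylsilyl)oxy]-2-hydroxybenzaldehyde | O=Cc1cc(Br)c(O[Si](C)(C)C(C)(C)C)cc1O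
F11 | step 7 | 2-{[3,4-bis(methoxymethoxy)-2,5-bis(3-methylbut-2-en-1-yl)phenyl]methoxy}-5-bromo-4-[(tert-butyldimethylsilyl)oxy]benzaldehyde | O=Cc1cc(Br)c(O[Si](C)(C)C(C)(C)C)cc1OCc1cc(CC=C(C)C)c(OCOC)c(OCOC)c1CC=C(C)C
F12 | step 7 | 2-{[3,4-bis(methoxymethoxy)-2,5-bis(3-methylbut-2-en-1-yl)phenyl]methoxy}-4-[(tert-butyldimethylsilyl)oxy]-5-(2-methylbut-3-en-2-yl)benzaldehyde | O=Cc1cc(C(C)(C)C=C)c(O[Si](C)(C)C(C)(C)C)cc1OCc1cc(CC=C(C)C)c(OCOC)c(OCOC)c1CC=C(C)C
F13 | step 12 | (2S)-2-[3,4-dihydroxy-2,5-bis(3-methylbut-2-en-1-yl)phenyl]-6-(2-methylbut-3-en-2-yl)-3,4-dihydro-2H-chromen-7-yl acetate | C=CC(C)(C)c1cc2c(cc1OC(C)=O)O[C@H](c1cc(CC=C(C)C)c(O)c(O)c1CC=C(C)C)CC2
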